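**Retrosynthetic overview**
1. Ring C (the pyran) is opened at O1–C2: flavan 18 comes from the (R)-phenol-alcohol 17 by Mitsunobu etherification with inversion.
2. The strategy rests on ring A: its three adjacent oxygen-bearing carbons C8a (O1), C8 (OMe) and C7 (OMe) map onto the carbonyl carbon and the two methoxy-bearing alkene carbons of a squarate-derived cyclobutenone, whose fourth carbon becomes C6.
3. Ring A is therefore cut at C5–C6 (Stille coupling) and C4a–C8a (six-electron closure of a dienylketene), giving chlorocyclobutenone 3 and (R,E)-alkenylstannane 12; the stannane's two alkene carbons become C5 and C4a.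
4. Chloride 3 comes from dimethyl squarate 1; stannane 12 comes from aryl bromide 7 and pent-4-ynoic acid 4 (Weinreb ketone synthesis, CBS reduction, silylation, hydrostannation).
5. Ring order: ring B is bought, ring A is built in step 8, ring C is closed last in step 10.

Key step: step 8

Remark: flavan numbering (O1, C2 to C4, C4a, C5 to C8, C8a) is used for the target's atoms throughout; chloride 3 is racemic by design because its C4 becomes the aromatic C6.

Step 1
Reactants: 1 dimethyl squarate
Product: 2 (±)-4-hydroxy-2,3-dimethoxycyclobut-2-en-1-one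
Conditions: LiAlH(O-t-Bu)3 (1.05 equiv), THF, −78 to −40 °C; pH 7 buffer work-up
Reagents that add atoms: none
Why: Mono 1,2-reduction of a squarate ester, in which the bulky single-hydride aluminate adds once to one of the two equivalent vinylogous ester carbonyls and a second addition is not expected at low temperature (known for dialkyl squarates); the neutral work-up avoids acid-induced collapse to the cyclobutenedione, and the new C4 centre is racemic and later lost.

Step 2
Reactants: 2 (±)-4-hydroxy-2,3-dimethoxycyclobut-2-en-1-one
Product: 3 (±)-4-chloro-2,3-dimethoxycyclobut-2-en-1-one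
Conditions: 1-chloro-N,N,2-trimethylprop-1-en-1-amine (1.05 equiv), CH2Cl2, −20 to 0 °C; filtered cold through a short Florisil plug and used at once
Reagents that add atoms: 1-chloro-N,N,2-trimethylprop-1-en-1-amine, CC(C)=C(Cl)N(C)C
Why: Deoxychlorination of an alcohol with an α-chloroenamine under neutral, water-free conditions with only one equivalent of chloride, which matters because C4 ionises easily and acid, water or excess halide would divert the material to methyl semisquarate; chloride should settle on C4 because that isomer keeps the vinylogous ester conjugation.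

Step 3
Reactants: 4 pent-4-ynoic acid
Product: 6 N-methoxy-N-methylpent-4-ynamide, via acyl imidazole 5 (not isolated)
Conditions: 1,1'-carbonyldiimidazole (CDI), CH2Cl2, rt; then MeNH(OMe)·HCl, rt
Reagents that add atoms: N,O-dimethylhydroxylamine hydrochloride, CNOC.Cl
Why: Amide formation through acyl imidazole 5, in which CDI activates the acid with loss of CO2 and the hydroxylamine then displaces imidazole; the terminal alkyne is inert.

Step 4
Reactants: 6 N-methoxy-N-methylpent-4-ynamide; 7 5-bromo-1,2,3-trimethoxybenzene
Product: 9 1-(3,4,5-trimethoxyphenyl)pent-4-yn-1-one, via aryl Grignard reagent 8 (not isolated)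
Conditions: 7, Mg, THF, reflux; then 6 (0.45 equiv), THF, 0 °C; aq. HCl work-up
Reagents that add atoms: none
Why: Weinreb ketone synthesis, in which magnesium inserts into the aryl bromide and Grignard reagent 8 adds once to the N-methoxy-N-methylamide, the ketone being released only on acidic work-up; 8 is used in excess because part of it is consumed by deprotonating the terminal alkyne, which is re-protonated on work-up.

Step 5
Reactants: 9 1-(3,4,5-trimethoxyphenyl)pent-4-yn-1-one
Product: 10 (R)-1-(3,4,5-trimethoxyphenyl)pent-4-yn-1-ol
Conditions: (S)-Me-CBS catalyst [(3aS)-1-methyl-3,3-diphenyltetrahydro-3H-pyrrolo[1,2-c][1,3,2]oxazaborole, 10 mol%], catecholborane, toluene, −78 to −40 °C; aq. NaOH work-up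
Reagents that add atoms: none
Why: Corey–Bakshi–Shibata reduction, in which the (S)-oxazaborolidine binds the ketone with the aryl group as the large substituent and hydride is delivered to the Si face, giving the (R)-carbinol as for other aryl alkyl ketones; catecholborane at low temperature does not hydroborate the terminal alkyne.

Step 6
Reactants: 10 (R)-1-(3,4,5-trimethoxyphenyl)pent-4-yn-1-ol
Product: 11 (R)-tert-butyldimethyl{[1-(3,4,5-trimethoxyphenyl)pent-4-yn-1-yl]oxy}silane
Conditions: TBSCl, imidazole, DMF, rt
Reagents that add atoms: tert-butyldimethylsilyl chloride, CC(C)(C)[Si](C)(C)Cl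
Why: Standard silylation of a secondary benzylic alcohol that leaves the stereocentre untouched; the ether is needed so that no hydroxyl is present when the ketene is generated in step 8.

Step 7
Reactants: 11 (R)-tert-butyldimethyl{[1-(3,4,5-trimethoxyphenyl)pent-4-yn-1-yl]oxy}silane
Product: 12 (R,E)-tributyl[5-(tert-butyldimethylsilyloxy)-5-(3,4,5-trimethoxyphenyl)pent-1-en-1-yl]stannane
Conditions: Bu3SnH, Pd2(dba)3 (cat.), Cy3P·HBF4, i-Pr2NEt, CH2Cl2, 0 °C to rt
Reagents that add atoms: tributyltin hydride, CCCC[SnH](CCCC)CCCC
Why: Palladium-catalysed hydrostannation of a terminal alkyne, in which syn addition of H and Sn gives the E alkene and the bulky tricyclohexylphosphine ligand directs tin to the terminal carbon in preference to the internal one; silyl ether and arene are inert.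

Step 8
Reactants: 3 (±)-4-chloro-2,3-dimethoxycyclobut-2-en-1-one; 12 (R,E)-tributyl[5-(tert-butyldimethylsilyloxy)-5-(3,4,5-trimethoxyphenyl)pent-1-en-1-yl]stannane
Product: 16 (R)-6-[3-(tert-butyldimethylsilyloxy)-3-(3,4,5-trimethoxyphenyl)propyl]-2,3-dimethoxyphenol, via 4-alkenylcyclobutenone 13 (not isolated), via dienylketene 14 (not isolated), via cyclohexa-2,4-dienone 15 (not isolated)
Conditions: 3 (1.3 equiv, freshly made), PdCl2(PhCN)2 (5 mol%), tri(2-furyl)phosphine (10 mol%), dioxane, 50 °C; then 100 °C
Reagents that add atoms: none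
Why: Zerovalent palladium, formed in the flask from PdCl2(PhCN)2 and a little stannane, inserts into the allylic C4–Cl bond of 3, the alkenyl group is transferred from tin with its E geometry intact and reductive elimination at the CH terminus gives 13, which makes the C5–C6 bond (Stille cross-coupling). At 100 °C 13 opens by four-electron conrotatory electrocyclic cleavage of its C1–C4 bond to dienylketene 14, and 14 closes ring A by six-electron disrotatory electrocyclisation between the ketene carbon (C8a) and the distal alkene carbon (C4a) to give dienone 15, whose enolisation to phenol 16 is irreversible. The closest known reaction type is the palladium-catalysed coupling of 4-chlorocyclobutenones with alkenylstannanes followed by thermal ring expansion to phenols, and the 3-alkoxy-4-alkenylcyclobutenone stage is the same as in the Danheiser benzannulation. No stereocentre is created in 16, since the C4 centre of 13 and the C6 centre of 15 both end as sp2 carbons of ring A and the remote (R)-silyl ether takes no part. The selectivity needed is regiochemical, namely coupling at C4 and not with allylic transposition at C2, and it is secured by C4 being the unsubstituted, less hindered terminus whose coupling product keeps the vinylogous ester conjugation; from there the pattern C8a–OH, C8–OMe, C7–OMe follows from connectivity. Ring opening is reversible while aromatisation is not, so the mode of opening that places the alkenyl group cis to the ketene is drained to 16, and the silyl ether ensures that no hydroxyl can trap 14.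

Step 9
Reactants: 16 (R)-6-[3-(tert-butyldimethylsilyloxy)-3-(3,4,5-trimethoxyphenyl)propyl]-2,3-dimethoxyphenol
Product: 17 (R)-6-[3-hydroxy-3-(3,4,5-trimethoxyphenyl)propyl]-2,3-dimethoxyphenol
Conditions: Bu4NF, THF, 0 °C to rt; aq. NH4Cl work-up
Reagents that add atoms: none
Why: Fluoride-induced cleavage of the silyl ether driven by Si–F bond formation; the phenol is only deprotonated and returns on work-up, and the C–O bond of the (R)-carbinol is not broken.

Step 10
Reactants: 17 (R)-6-[3-hydroxy-3-(3,4,5-trimethoxyphenyl)propyl]-2,3-dimethoxyphenol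
Product: 18 (2S)-7,8,3',4',5'-pentamethoxyflavan
Conditions: PPh3, DIAD (diisopropyl azodicarboxylate), THF, 0 °C
Reagents that add atoms: none
Why: Intramolecular Mitsunobu etherification, in which the PPh3–DIAD pair activates the benzylic hydroxyl and the phenol oxygen on C8a displaces it in a 6-exo-tet SN2 closure with inversion, so the (R)-carbinol becomes (2S)-C2 (the CIP order O > aryl > CH2 > H is unchanged); the reaction is run cold to keep SN2 displacement ahead of benzylic ionisation.

**Compound list**
1 | dimethyl squarate (3,4-dimethoxycyclobut-3-ene-1,2-dione) | COC1=C(OC)C(=O)C1=O | starting material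
2 | (±)-4-hydroxy-2,3-dimethoxycyclobut-2-en-1-one | COC1=C(OC)C(O)C1=O | intermediate
3 | (±)-4-chloro-2,3-dimethoxycyclobut-2-en-1-one | COC1=C(OC)C(Cl)C1=O | intermediate
4 | pent-4-ynoic acid | C#CCCC(=O)O | starting material
5 | 1-(imidazol-1-yl)pent-4-yn-1-one | C#CCCC(=O)n1ccnc1 | intermediate
6 | N-methoxy-N-methylpent-4-ynamide | C#CCCC(=O)N(C)OC | intermediate
7 | 5-bromo-1,2,3-trimethoxybenzene | COc1cc(Br)cc(OC)c1OC | starting material
8 | (3,4,5-trimethoxyphenyl)magnesium bromide | COc1cc([Mg]Br)cc(OC)c1OC | intermediate
9 | 1-(3,4,5-trimethoxyphenyl)pent-4-yn-1-one | C#CCCC(=O)c1cc(OC)c(OC)c(OC)c1 | intermediate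
10 | (R)-1-(3,4,5-trimethoxyphenyl)pent-4-yn-1-ol | C#CCC[C@@H](O)c1cc(OC)c(OC)c(OC)c1 | intermediate
11 | (R)-tert-butyldimethyl{[1-(3,4,5-trimethoxyphenyl)pent-4-yn-1-yl]oxy}silane | C#CCC[C@@H](O[Si](C)(C)C(C)(C)C)c1cc(OC)c(OC)c(OC)c1 | intermediate
12 | (R,E)-tributyl[5-(tert-butyldimethylsilyloxy)-5-(3,4,5-trimethoxyphenyl)pent-1-en-1-yl]stannane | CCCC[Sn](CCCC)(CCCC)/C=C/CC[C@@H](O[Si](C)(C)C(C)(C)C)c1cc(OC)c(OC)c(OC)c1 | intermediate
13 | 4-[(1E,5R)-5-(tert-butyldimethylsilyloxy)-5-(3,4,5-trimethoxyphenyl)pent-1-en-1-yl]-2,3-dimethoxycyclobut-2-en-1-one (both C4 epimers) | COC1=C(OC)C(/C=C/CC[C@@H](O[Si](C)(C)C(C)(C)C)c2cc(OC)c(OC)c(OC)c2)C1=O | intermediate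
14 | (3E,5E,9R)-9-(tert-butyldimethylsilyloxy)-2,3-dimethoxy-9-(3,4,5-trimethoxyphenyl)nona-1,3,5-trien-1-one | O=C=C(OC)/C(OC)=C\C=C\CC[C@@H](O[Si](C)(C)C(C)(C)C)c1cc(OC)c(OC)c(OC)c1 | intermediate
15 | 6-[(3R)-3-(tert-butyldimethylsilyloxy)-3-(3,4,5-trimethoxyphenyl)propyl]-2,3-dimethoxycyclohexa-2,4-dien-1-one (both C6 epimers) | COC1=C(OC)C=CC(CC[C@@H](O[Si](C)(C)C(C)(C)C)c2cc(OC)c(OC)c(OC)c2)C1=O | intermediate
16 | (R)-6-[3-(tert-butyldimethylsilyloxy)-3-(3,4,5-trimethoxyphenyl)propyl]-2,3-dimethoxyphenol | COc1ccc(CC[C@@H](O[Si](C)(C)C(C)(C)C)c2cc(OC)c(OC)c(OC)c2)c(O)c1OC | intermediate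
17 | (R)-6-[3-hydroxy-3-(3,4,5-trimethoxyphenyl)propyl]-2,3-dimethoxyphenol | COc1ccc(CC[C@@H](O)c2cc(OC)c(OC)c(OC)c2)c(O)c1OC | intermediate
18 | (2S)-7,8,3',4',5'-pentamethoxyflavan [(2S)-7,8-dimethoxy-2-(3,4,5-trimethoxyphenyl)chromane] | COc1cc([C@@H]2CCc3ccc(OC)c(OC)c3O2)cc(OC)c1OC | target

**Step count**
Total: 10 steps. Longest linear sequence: 8 steps (steps 3 to 10, from pent-4-ynoic acid 4); the squarate branch joins after 2 steps.

**Steps most likely to fail**

Step 8 (key step). The labile chloride may ionise or hydrolyse before oxidative addition. The alkenyl group may be delivered with allylic transposition to C2 of the four-membered ring, which after ring expansion would put the methoxy groups on C6 and C7. The donor-substituted cyclobutenone may also resist ring opening and decompose on prolonged heating. The fallback buys ring A instead of building it and uses known dihydrochalcone chemistry. It sets out from bromide 7, whose Grignard reagent 8 is acylated with N-methoxy-N-methylacetamide (THF, 0 °C) to give 1-(3,4,5-trimethoxyphenyl)ethan-1-one F1. Claisen–Schmidt condensation of this ketone with commercial 2-hydroxy-3,4-dimethoxybenzaldehyde (KOH, EtOH, rt) should give (E)-3-(2-hydroxy-3,4-dimethoxyphenyl)-1-(3,4,5-trimethoxyphenyl)prop-2-en-1-one F2. Hydrogenation of the alkene (H2, Pd/C, EtOAc) should give 3-(2-hydroxy-3,4-dimethoxyphenyl)-1-(3,4,5-trimethoxyphenyl)propan-1-one F3. Noyori asymmetric transfer hydrogenation with RuCl[(R,R)-TsDPEN](p-cymene) and HCO2H–Et3N then reduces the aryl ketone to the (R)-carbinol, and the fallback comes back to the route at diol 17, one step before the target.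

Step 2. Ionisation at C4 during or after chlorination, followed by loss of a methyl group or by hydrolysis, would drain the material to methyl semisquarate. The fallback replaces the halide by a less ionisable allylic ester. It sets out from alcohol 2, which is acetylated (Ac2O, pyridine, CH2Cl2, 0 °C) to (±)-2,3-dimethoxy-4-oxocyclobut-2-en-1-yl acetate F4. This acetate is used in place of 3 in the known Stille coupling of allylic acetates with alkenylstannanes (stannane 12, Pd(dba)2, LiCl, DMF, rt, then heating), in which zerovalent palladium itself ionises the C4–O bond. The route is rejoined at phenol 16 through the same in-flask intermediates 13 to 15.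

Step 7. Tin may be delivered in part to the internal alkyne carbon, or the alkene geometry may scramble, and the isomeric stannanes would carry through the benzannulation to isomeric phenols that are hard to separate. The fallback is a stoichiometric hydrometallation with fixed regio- and stereochemistry. It sets out from alkyne 11; hydrozirconation with Cp2Zr(H)Cl (THF, rt) gives the (E)-alkenylzirconocene chloride F5 by syn addition with zirconium on the terminal carbon. Iodine then cleaves the C–Zr bond with retention to give the (R,E)-vinyl iodide F6. Iodine–lithium exchange (t-BuLi, Et2O, −78 °C) to the alkenyllithium F7, followed by Bu3SnCl, returns the route to stannane 12 as a single isomer.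

**Further compounds**
F1 | step 8 | 1-(3,4,5-trimethoxyphenyl)ethan-1-one | CC(=O)c1cc(OC)c(OC)c(OC)c1
F2 | step 8 | (E)-3-(2-hydroxy-3,4-dimethoxyphenyl)-1-(3,4,5-trimethoxyphenyl)prop-2-en-1-one | O=C(/C=C/c1ccc(OC)c(OC)c1O)c1cc(OC)c(OC)c(OC)c1
F3 | step 8 | 3-(2-hydroxy-3,4-dimethoxyphenyl)-1-(3,4,5-trimethoxyphenyl)propan-1-one | O=C(CCc1ccc(OC)c(OC)c1O)c1cc(OC)c(OC)c(OC)c1
F4 | step 2 | (±)-2,3-dimethoxy-4-oxocyclobut-2-en-1-yl acetate | COC1=C(OC)C(OC(C)=O)C1=O
F5 | step 7 | chlorobis(cyclopentadienyl)[(1E,5R)-5-(tert-butyldimethylsilyloxy)-5-(3,4,5-trimethoxyphenyl)pent-1-en-1-yl]zirconium | Cl[Zr](/C=C/CC[C@@H](O[Si](C)(C)C(C)(C)C)c1cc(OC)c(OC)c(OC)c1)(C1C=CC=C1)C1C=CC=C1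
F6 | step 7 | (R,E)-tert-butyl{[5-iodo-1-(3,4,5-trimethoxyphenyl)pent-4-en-1-yl]oxy}dimethylsilane | I/C=C/CC[C@@H](O[Si](C)(C)C(C)(C)C)c1cc(OC)c(OC)c(OC)c1
F7 | step 7 | [(1E,5R)-5-(tert-butyldimethylsilyloxy)-5-(3,4,5-trimethoxyphenyl)pent-1-en-1-yl]lithium | [Li]/C=C/CC[C@@H](O[Si](C)(C)C(C)(C)C)c1cc(OC)c(OC)c(OC)c1
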